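**Retrosynthetic overview**

1. Locants: dioxane O1–O2–C3–C4–C5–C6, side chain C7 (the CH2 on C6) to C14, acid carbons C2' and C1'. Target 36 comes from dioxane-ethanol 34 by oxidation of C1'.
2. The 1,2-dioxane is opened at O2–C3 (6-exo SN2 attack of a C6 hydroperoxide on a C3/C1' oxetane, a temporary ring, with inversion at C3) and at C6–O1 (Markovnikov hydroperoxysilylation of the C6=C7 alkene 31).
3. Enabling feature: C7 is the single CH2 between the fully substituted peroxy carbon C6 of the dioxane ring and the methyl-bearing C8. Because the C6–O1 bond can be grown from a C6=C7 double bond, C7 can be sp2, and C7–C8 is made by a stereoretentive Zweifel coupling of alkenyl iodide 27 (fragment A, C1'–C7) with secondary boronic ester 13 (fragment B, C8–C14).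
4. 13 comes from BuBpin by two sparteine-controlled lithiation–borylations (C10, C8) around one Matteson CH2 insertion; 27 comes from Evans alkylation (C4), Brown allylation (C3), ozonolysis/reduction, oxetane closure and ethylcupration–iodination.
5. Ring order: oxetane first (step 10), 1,2-dioxane last (step 14); the oxetane is consumed as the dioxane closes.

Key step: step 12

Remark 1: C6 arises in step 13 from a planar tertiary radical flanked by two similar CH2 groups, so both C6 epimers are expected there; they are carried to step 14 and separated as the cyclic diastereomers.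
Remark 2: ethyl 2,4,6-triisopropylbenzoate (10), (R)-4-benzyl-3-butanoyloxazolidin-2-one (14), (+)-sparteine and (+)-B-methoxydiisopinocampheylborane are taken as purchasable.

**Route**

Step 1
Reactants: 1 2,4,6-triisopropylbenzoic acid; 2 1-bromopropane
Product: 3 propyl 2,4,6-triisopropylbenzoate
Conditions: K2CO3, DMF, 60 °C
Reagents that add atoms: none
Why: Carboxylate O-alkylation (SN2 at the primary bromide) is insensitive to the bulk around the carboxyl group, which makes the hindered ester accessible.

Step 2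
Reactants: 3 propyl 2,4,6-triisopropylbenzoate; 4 2-butyl-4,4,5,5-tetramethyl-1,3,2-dioxaborolane
Product: 7 2-[(S)-heptan-3-yl]-4,4,5,5-tetramethyl-1,3,2-dioxaborolane, via lithiated ester 5 (not isolated), via boronate complex 6 (not isolated)
Conditions: sec-BuLi, (+)-sparteine, Et2O, −78 °C, 5 h; then 4, −78 °C; then 35 °C, 16 h
Reagents that add atoms: none
Why: Sparteine-mediated asymmetric deprotonation removes the pro-R hydrogen next to oxygen, the configurationally stable carbenoid adds to boron with retention and the butyl group then migrates with inversion at carbon as the hindered benzoate leaves (lithiation–borylation, a stereospecific 1,2-metallate rearrangement), so C10 is set by the chiral diamine.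

Step 3
Reactants: 7 2-[(S)-heptan-3-yl]-4,4,5,5-tetramethyl-1,3,2-dioxaborolane
Product: 9 2-[(S)-2-ethylhexyl]-4,4,5,5-tetramethyl-1,3,2-dioxaborolane, via chloromethyl boronate 8 (not isolated)
Conditions: BrCH2Cl, n-BuLi, Et2O, −78 → 23 °C
Reagents that add atoms: bromochloromethane, ClCBr
Why: Matteson homologation, in which chloromethyllithium adds to boron and the secondary alkyl group migrates with retention while chloride leaves, so C10 is untouched.

Step 4
Reactants: 9 2-[(S)-2-ethylhexyl]-4,4,5,5-tetramethyl-1,3,2-dioxaborolane; 10 ethyl 2,4,6-triisopropylbenzoate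
Product: 13 2-[(2S,4S)-4-ethyloctan-2-yl]-4,4,5,5-tetramethyl-1,3,2-dioxaborolane, via lithiated ester 11 (not isolated), via boronate complex 12 (not isolated)
Conditions: 10, sec-BuLi, (+)-sparteine, Et2O, −78 °C, 5 h; then 9, −78 °C; then 35 °C, 16 h
Reagents that add atoms: none
Why: Second lithiation–borylation with the same diamine, in which the (R)-1-lithioethyl benzoate is borylated with retention and the 2-ethylhexyl group migrates with inversion at the carbenoid carbon, so C8 is set under reagent control irrespective of C10.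

Step 5
Reactants: 14 (R)-4-benzyl-3-butanoyloxazolidin-2-one; 15 3-bromoprop-1-yne
Product: 17 (R)-4-benzyl-3-[(S)-2-ethylpent-4-ynoyl]oxazolidin-2-one, via sodium enolate 16 (not isolated)
Conditions: NaN(SiMe3)2, THF, −78 °C; then 15, −78 → −40 °C
Reagents that add atoms: none
Why: Evans alkylation, in which the chelated (Z)-sodium enolate is alkylated by the reactive propargylic bromide on the face opposite the benzyl group, which sets C4.

Step 6
Reactants: 17 (R)-4-benzyl-3-[(S)-2-ethylpent-4-ynoyl]oxazolidin-2-one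
Product: 18 (S)-2-ethylpent-4-yn-1-ol
Conditions: LiBH4, MeOH (1 equiv), Et2O, 0 °C
Reagents that add atoms: none
Why: Reductive removal of the auxiliary by hydride attack at the exocyclic imide carbonyl gives the primary alcohol without touching the α-stereocentre.

Step 7
Reactants: 18 (S)-2-ethylpent-4-yn-1-ol
Product: 19 (S)-2-ethylpent-4-ynal
Conditions: Dess–Martin periodinane, NaHCO3, CH2Cl2, 0 → 23 °C; used at once as a solution
Reagents that add atoms: none
Why: Dess–Martin oxidation under buffered, non-basic conditions should give the α-branched aldehyde without epimerisation.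

Step 8
Reactants: 19 (S)-2-ethylpent-4-ynal
Product: 21 (4R,5S)-5-ethyloct-1-en-7-yn-4-ol, via borinate ester 20 (not isolated)
Conditions: (+)-Ipc2BOMe, CH2=CHCH2MgBr, Et2O, −78 → 23 °C; then 19, −78 °C; then NaOH, H2O2, 23 °C
Reagents that add atoms: allylmagnesium bromide, C=CC[Mg]Br
Why: Brown allylation, in which the allyl group is delivered through a chair-like six-membered transition state whose facial preference is dictated by the isopinocampheyl groups, so C3 is set by the reagent (R here, anti to the C4 ethyl) and not by the weakly biased α-centre.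

Step 9
Reactants: 21 (4R,5S)-5-ethyloct-1-en-7-yn-4-ol
Product: 23 (3R,4S)-4-ethylhept-6-yne-1,3-diol, via ozonide 22 (not isolated)
Conditions: O3, CH2Cl2, −78 °C (to the first persistent blue); then NaBH4, MeOH, −78 → 23 °C
Reagents that add atoms: ozone, [O-][O+]=O
Why: Ozone cleaves the terminal alkene much faster than the terminal alkyne, and borohydride reduction of the ozonide gives the 1,3-diol directly.

Step 10
Reactants: 23 (3R,4S)-4-ethylhept-6-yne-1,3-diol
Product: 25 (R)-2-[(S)-hex-5-yn-3-yl]oxetane, via primary tosylate 24 (not isolated)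
Conditions: TsCl, pyridine, CH2Cl2, 0 °C; then KOC(CH3)3, THF, 0 → 23 °C
Reagents that add atoms: none
Why: Selective sulfonylation of the unhindered primary hydroxyl followed by intramolecular Williamson etherification (4-exo-tet) closes the oxetane with retention at C3, since the C3–O bond is not broken; the ring protects both oxygens and stores the C3 leaving group.

Step 11
Reactants: 25 (R)-2-[(S)-hex-5-yn-3-yl]oxetane
Product: 27 (R)-2-[(3S,5E)-5-ethyl-6-iodohex-5-en-3-yl]oxetane, via alkenylcopper 26 (not isolated)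
Conditions: EtMgBr, CuBr·SMe2, Et2O/Me2S, −45 °C; then 25, −25 °C; then I2, −78 → 0 °C
Reagents that add atoms: ethylmagnesium bromide, CC[Mg]Br; iodine, I-I
Why: syn-Carbocupration of the terminal alkyne by ethylcopper·MgBr2 places copper on the terminal carbon and ethyl on the internal one, and iodinolysis with retention gives the (E)-alkenyl iodide, whose geometry only matters for purity because it is erased in step 13.

Step 12
Reactants: 27 (R)-2-[(3S,5E)-5-ethyl-6-iodohex-5-en-3-yl]oxetane; 13 2-[(2S,4S)-4-ethyloctan-2-yl]-4,4,5,5-tetramethyl-1,3,2-dioxaborolane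
Product: 31 (R)-2-[(3S,5Z,7S,9S)-5,9-diethyl-7-methyltridec-5-en-3-yl]oxetane, via alkenyllithium 28 (not isolated), via boronate complex 29 (not isolated), via iodoboronate 30 (not isolated)
Conditions: 27, tert-BuLi (2.1 equiv), Et2O, −78 °C; then 13, THF, −78 °C; then I2, THF, −78 °C; then NaOCH3, MeOH, −78 → 23 °C
Reagents that add atoms: none
Why: Iodine–lithium exchange gives alkenyllithium 28, which adds to the boron of 13 to give ate complex 29; iodine then activates the C6=C7 bond and C8 migrates from boron to C7 in a concerted, stereoretentive 1,2-metallate shift to give 30, from which methoxide triggers anti elimination of boron and iodine (Zweifel olefination of a secondary alkylboronic ester with a substituted alkenyllithium, a well-precedented class). No ring is closed and no new stereocentre is created: the step only has to carry the C8 configuration of 13 across, which the suprafacial boron-to-carbon migration secures, while C10, C4 and C3 are remote spectators. The union joins an eleven-carbon and a ten-carbon fragment at the CH2 next to the future quaternary peroxy carbon, a position that an SN2 alkylation could not reach. The (Z) geometry that follows from the (E) iodide is of no consequence, because step 13 planarises C6. The selectivity needed is attack of 28 at boron rather than at the oxetane, which the low temperature and the absence of a Lewis acid should secure.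

Step 13
Reactants: 31 (R)-2-[(3S,5Z,7S,9S)-5,9-diethyl-7-methyltridec-5-en-3-yl]oxetane
Product: 32 triethyl{[(3S,7S,9S)-5,9-diethyl-7-methyl-3-((R)-oxetan-2-yl)tridecan-5-yl]peroxy}silane (both epimers at the peroxy carbon C6)
Conditions: Co(thd)2 (10 mol %; thd = 2,2,6,6-tetramethylheptane-3,5-dionate), O2 (1 atm), Et3SiH, ClCH2CH2Cl, 23 °C
Reagents that add atoms: dioxygen, O=O; triethylsilane, CC[SiH](CC)CC
Why: Mukaiyama–Isayama hydroperoxysilylation, in which a cobalt hydride transfers hydrogen to C7, the tertiary C6 radical is trapped by O2 and the peroxyl radical is silylated, so oxygen ends at the more substituted carbon; the radical is planar, so no facial control is expected and both C6 epimers should form.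

Step 14
Reactants: 32 triethyl{[(3S,7S,9S)-5,9-diethyl-7-methyl-3-((R)-oxetan-2-yl)tridecan-5-yl]peroxy}silane (both C6 epimers)
Product: 34 2-[(3S,4S,6R)-4,6-diethyl-6-((2S,4S)-4-ethyl-2-methyloctyl)-1,2-dioxan-3-yl]ethan-1-ol, via hydroperoxide 33 (not isolated)
Conditions: Bu4NF, THF, 0 °C, then NH4Cl (aq); then Me3SiOTf (0.3 equiv), CH2Cl2, −40 → 0 °C; chromatographic separation of the C6 epimers
Reagents that add atoms: none
Why: Fluoride frees the tertiary hydroperoxide, whose terminal oxygen opens the Lewis-acid-activated oxetane at C3 in a 6-exo SN2 reaction with inversion (intramolecular hydroperoxide–oxetane opening), which turns (3R) into the required (3S) and releases the primary alcohol; the (6R) and (6S) dioxanes are diastereomers and the (6R) isomer is to be isolated by chromatography.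

Step 15
Reactants: 34 2-[(3S,4S,6R)-4,6-diethyl-6-((2S,4S)-4-ethyl-2-methyloctyl)-1,2-dioxan-3-yl]ethan-1-ol
Product: 36 2-[(3S,4S,6R)-4,6-diethyl-6-((2S,4S)-4-ethyl-2-methyloctyl)-1,2-dioxan-3-yl]acetic acid, via aldehyde 35 (not isolated)
Conditions: TEMPO (20 mol %), PhI(OAc)2, MeCN/H2O, 23 °C
Reagents that add atoms: water, O
Why: Oxoammonium-mediated oxidation takes the primary alcohol through the aldehyde hydrate to the acid under near-neutral conditions that should neither reduce the O–O bond nor promote β-elimination of the peroxide.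

**Compound list**

1 | 2,4,6-triisopropylbenzoic acid | CC(C)c1cc(C(C)C)c(C(=O)O)c(C(C)C)c1 | starting material
2 | 1-bromopropane | CCCBr | starting material
3 | propyl 2,4,6-triisopropylbenzoate | CCCOC(=O)c1c(C(C)C)cc(C(C)C)cc1C(C)C | intermediate
4 | 2-butyl-4,4,5,5-tetramethyl-1,3,2-dioxaborolane | CCCCB1OC(C)(C)C(C)(C)O1 | starting material
5 | (R)-1-lithiopropyl 2,4,6-triisopropylbenzoate ((+)-sparteine complex) | CC[C@@H]([Li])OC(=O)c1c(C(C)C)cc(C(C)C)cc1C(C)C | intermediate
6 | lithium butyl[(R)-1-(2,4,6-triisopropylbenzoyloxy)propyl](pinacolato)borate | CCCC[B-]1(OC(C)(C)C(C)(C)O1)[C@H](CC)OC(=O)c1c(C(C)C)cc(C(C)C)cc1C(C)C.[Li+] | intermediate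
7 | 2-[(S)-heptan-3-yl]-4,4,5,5-tetramethyl-1,3,2-dioxaborolane | CCCC[C@H](CC)B1OC(C)(C)C(C)(C)O1 | intermediate
8 | lithium (chloromethyl)[(S)-heptan-3-yl](pinacolato)borate | CCCC[C@H](CC)[B-]1(CCl)OC(C)(C)C(C)(C)O1.[Li+] | intermediate
9 | 2-[(S)-2-ethylhexyl]-4,4,5,5-tetramethyl-1,3,2-dioxaborolane | CCCC[C@H](CC)CB1OC(C)(C)C(C)(C)O1 | intermediate
10 | ethyl 2,4,6-triisopropylbenzoate | CCOC(=O)c1c(C(C)C)cc(C(C)C)cc1C(C)C | starting material
11 | (R)-1-lithioethyl 2,4,6-triisopropylbenzoate ((+)-sparteine complex) | C[C@@H]([Li])OC(=O)c1c(C(C)C)cc(C(C)C)cc1C(C)C | intermediate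
12 | lithium [(S)-2-ethylhexyl][(R)-1-(2,4,6-triisopropylbenzoyloxy)ethyl](pinacolato)borate | CCCC[C@H](CC)C[B-]1(OC(C)(C)C(C)(C)O1)[C@H](C)OC(=O)c1c(C(C)C)cc(C(C)C)cc1C(C)C.[Li+] | intermediate
13 | 2-[(2S,4S)-4-ethyloctan-2-yl]-4,4,5,5-tetramethyl-1,3,2-dioxaborolane | CCCC[C@H](CC)C[C@H](C)B1OC(C)(C)C(C)(C)O1 | intermediate
14 | (R)-4-benzyl-3-butanoyloxazolidin-2-one | CCCC(=O)N1[C@H](Cc2ccccc2)COC1=O | starting material
15 | 3-bromoprop-1-yne | C#CCBr | starting material
16 | sodium (Z)-enolate of 14 | CC/C=C(\[O-])N1[C@H](Cc2ccccc2)COC1=O.[Na+] | intermediate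
17 | (R)-4-benzyl-3-[(S)-2-ethylpent-4-ynoyl]oxazolidin-2-one | C#CC[C@H](CC)C(=O)N1[C@H](Cc2ccccc2)COC1=O | intermediate
18 | (S)-2-ethylpent-4-yn-1-ol | C#CC[C@H](CC)CO | intermediate
19 | (S)-2-ethylpent-4-ynal | C#CC[C@H](CC)C=O | intermediate
20 | (4R,5S)-5-ethyloct-1-en-7-yn-4-yl diisopinocampheylborinate | C#CC[C@H](CC)[C@@H](CC=C)OB([C@H]1C[C@H]2C[C@@H]([C@@H]1C)C2(C)C)[C@H]1C[C@H]2C[C@@H]([C@@H]1C)C2(C)C | intermediate
21 | (4R,5S)-5-ethyloct-1-en-7-yn-4-ol | C#CC[C@H](CC)[C@@H](CC=C)O | intermediate
22 | (2R,3S)-3-ethyl-1-(1,2,4-trioxolan-3-yl)hex-5-yn-2-ol (ozonide, trioxolane carbon unassigned) | C#CC[C@H](CC)[C@@H](CC1OCOO1)O | intermediate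
23 | (3R,4S)-4-ethylhept-6-yne-1,3-diol | C#CC[C@H](CC)[C@@H](CCO)O | intermediate
24 | (3R,4S)-4-ethyl-3-hydroxyhept-6-yn-1-yl 4-methylbenzenesulfonate | C#CC[C@H](CC)[C@@H](CCOS(=O)(=O)c1ccc(C)cc1)O | intermediate
25 | (R)-2-[(S)-hex-5-yn-3-yl]oxetane | C#CC[C@H](CC)[C@H]1CCO1 | intermediate
26 | [(1E,4S)-2-ethyl-4-((R)-oxetan-2-yl)hex-1-en-1-yl]copper (MgBr2 complex) | [Cu]/C=C(\CC)C[C@H](CC)[C@H]1CCO1 | intermediate
27 | (R)-2-[(3S,5E)-5-ethyl-6-iodohex-5-en-3-yl]oxetane | I/C=C(\CC)C[C@H](CC)[C@H]1CCO1 | intermediate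
28 | [(1E,4S)-2-ethyl-4-((R)-oxetan-2-yl)hex-1-en-1-yl]lithium | [Li]/C=C(\CC)C[C@H](CC)[C@H]1CCO1 | intermediate
29 | lithium [(2S,4S)-4-ethyloctan-2-yl][(1E,4S)-2-ethyl-4-((R)-oxetan-2-yl)hex-1-en-1-yl](pinacolato)borate | CCCC[C@H](CC)C[C@H](C)[B-]1(OC(C)(C)C(C)(C)O1)/C=C(\CC)C[C@H](CC)[C@H]1CCO1.[Li+] | intermediate
30 | 2-[(3S,7S,9S)-5,9-diethyl-5-iodo-7-methyl-3-((R)-oxetan-2-yl)tridecan-6-yl]-4,4,5,5-tetramethyl-1,3,2-dioxaborolane (anti adduct from either alkene face) | CCCC[C@H](CC)C[C@H](C)C(B1OC(C)(C)C(C)(C)O1)C(I)(CC)C[C@H](CC)[C@H]1CCO1 | intermediate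
31 | (R)-2-[(3S,5Z,7S,9S)-5,9-diethyl-7-methyltridec-5-en-3-yl]oxetane | CCCC[C@H](CC)C[C@H](C)/C=C(/CC)C[C@H](CC)[C@H]1CCO1 | intermediate
32 | triethyl{[(3S,7S,9S)-5,9-diethyl-7-methyl-3-((R)-oxetan-2-yl)tridecan-5-yl]peroxy}silane (both C6 epimers) | CCCC[C@H](CC)C[C@H](C)CC(CC)(OO[Si](CC)(CC)CC)C[C@H](CC)[C@H]1CCO1 | intermediate
33 | (3S,7S,9S)-5,9-diethyl-7-methyl-3-((R)-oxetan-2-yl)tridecan-5-yl hydroperoxide (both C6 epimers) | CCCC[C@H](CC)C[C@H](C)CC(CC)(OO)C[C@H](CC)[C@H]1CCO1 | intermediate
34 | 2-[(3S,4S,6R)-4,6-diethyl-6-((2S,4S)-4-ethyl-2-methyloctyl)-1,2-dioxan-3-yl]ethan-1-ol | CCCC[C@H](CC)C[C@H](C)C[C@]1(CC)C[C@H](CC)[C@H](CCO)OO1 | intermediate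
35 | 2-[(3S,4S,6R)-4,6-diethyl-6-((2S,4S)-4-ethyl-2-methyloctyl)-1,2-dioxan-3-yl]acetaldehyde | CCCC[C@H](CC)C[C@H](C)C[C@]1(CC)C[C@H](CC)[C@H](CC=O)OO1 | intermediate
36 | 2-[(3S,4S,6R)-4,6-diethyl-6-((2S,4S)-4-ethyl-2-methyloctyl)-1,2-dioxan-3-yl]acetic acid | CCCC[C@H](CC)C[C@H](C)C[C@]1(CC)C[C@H](CC)[C@H](CC(=O)O)OO1 | target

**Step count and risks**

Total: 15 steps. Longest linear sequence: 11 steps (14 → 36, steps 5–15); fragment B joins after 4 steps.

Step 13 (hydroperoxysilylation). What may go wrong: hydrogen-atom transfer to the hindered (Z)-trisubstituted alkene may be slow, so that alkene isomerisation, over-reduction of the peroxide to the tertiary alcohol and attack of the cobalt salt on the oxetane gain ground; in addition the radical trapping is not expected to distinguish the two faces at C6. Fallback (ionic instead of radical oxygenation): setting out from 31, Hg(OAc)2 and anhydrous H2O2 in CH2Cl2 at 0 °C should add across C6=C7 in the Markovnikov, anti sense to give the β-(acetoxymercurio) tertiary hydroperoxide F1, and NaBH4/NaOH at 0 °C should replace mercury by hydrogen to give hydroperoxide 33, where the route is rejoined at the second stage of step 14. This path is likewise not expected to control C6, so the separation in step 14 stays in place.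

Step 14 (oxetane opening). What may go wrong: under the Lewis acid the tertiary hydroperoxide may ionise or undergo Hock-type carbon-to-oxygen migration faster than it attacks the activated oxetane, or the oxetane may be opened by an external nucleophile. Fallback (base-mediated closure on a sulfonate instead of acid-mediated closure on the oxetane): setting out from 31, MgBr2·OEt2 in Et2O should open the oxetane at its unhindered CH2 to give (3R,4S,6Z,8S,10S)-1-bromo-4,6,10-triethyl-8-methyltetradec-6-en-3-ol F2 with C3 untouched; MsCl/Et3N gives the mesylate F3; the conditions of step 13 give the silyl peroxide F4 as both C6 epimers; Bu4NF in THF at 0 °C then frees the peroxide anion, which displaces the secondary mesylate in a 6-exo-tet SN2 reaction with inversion at C3 to give the bromoethyl dioxane F5, whose C6 epimers are separated; CsOAc in DMF gives the acetate F6, and K2CO3 in MeOH at 0 °C returns alcohol 34.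

Step 12 (key step). What may go wrong: the β,β-disubstituted alkenyllithium may add sluggishly to the hindered secondary boronic ester or attack its own oxetane on warming, and incomplete ate-complex formation would leave 13 unproductive. Fallback (cross-coupling instead of 1,2-metallate rearrangement, same bond): setting out from 13 and 27, tert-BuLi converts 13 into the tert-butyl boronate complex F7, Zn(OAc)2 takes over the secondary alkyl group with retention to give the alkylzinc acetate F8, and Pd(OAc)2/CPhos-catalysed Negishi coupling with 27 should give the (E)-alkene F9 with retention at C8 and at the double bond. F9 is the geometric isomer of 31 and rejoins the route at 32, because step 13 erases the alkene geometry.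

**Further compounds**

F1 | step 13 | (3S,7S,9S)-6-(acetoxymercurio)-5,9-diethyl-7-methyl-3-((R)-oxetan-2-yl)tridecan-5-yl hydroperoxide (anti adduct from either face) | CCCC[C@H](CC)C[C@H](C)C([Hg]OC(C)=O)C(CC)(OO)C[C@H](CC)[C@H]1CCO1
F2 | step 14 | (3R,4S,6Z,8S,10S)-1-bromo-4,6,10-triethyl-8-methyltetradec-6-en-3-ol | CCCC[C@H](CC)C[C@H](C)/C=C(/CC)C[C@H](CC)[C@@H](CCBr)O
F3 | step 14 | (3R,4S,6Z,8S,10S)-1-bromo-4,6,10-triethyl-8-methyltetradec-6-en-3-yl methanesulfonate | CCCC[C@H](CC)C[C@H](C)/C=C(/CC)C[C@H](CC)[C@@H](CCBr)OS(C)(=O)=O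
F4 | step 14 | (3R,4S,8S,10S)-1-bromo-4,6,10-triethyl-8-methyl-6-(triethylsilylperoxy)tetradecan-3-yl methanesulfonate (both C6 epimers) | CCCC[C@H](CC)C[C@H](C)CC(CC)(OO[Si](CC)(CC)CC)C[C@H](CC)[C@@H](CCBr)OS(C)(=O)=O
F5 | step 14 | (3S,4S,6R)-3-(2-bromoethyl)-4,6-diethyl-6-((2S,4S)-4-ethyl-2-methyloctyl)-1,2-dioxane | CCCC[C@H](CC)C[C@H](C)C[C@]1(CC)C[C@H](CC)[C@H](CCBr)OO1
F6 | step 14 | 2-[(3S,4S,6R)-4,6-diethyl-6-((2S,4S)-4-ethyl-2-methyloctyl)-1,2-dioxan-3-yl]ethyl acetate | CCCC[C@H](CC)C[C@H](C)C[C@]1(CC)C[C@H](CC)[C@H](CCOC(C)=O)OO1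
F7 | step 12 | lithium tert-butyl[(2S,4S)-4-ethyloctan-2-yl](pinacolato)borate | CCCC[C@H](CC)C[C@H](C)[B-]1(C(C)(C)C)OC(C)(C)C(C)(C)O1.[Li+]
F8 | step 12 | [(2S,4S)-4-ethyloctan-2-yl]zinc acetate | CCCC[C@H](CC)C[C@H](C)[Zn]OC(C)=O
F9 | step 12 | (R)-2-[(3S,5E,7S,9S)-5,9-diethyl-7-methyltridec-5-en-3-yl]oxetane | CCCC[C@H](CC)C[C@H](C)/C=C(\CC)C[C@H](CC)[C@H]1CCO1
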